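**Plan** (ring atoms of the target: C1 = C(CH3)Cl, C2 = CH2, C3 = C(CH3)(bromovinyl), C4 = CHBr, C5 = CH2, C6 = CHCl)
Retrosynthesis: both C–Cl bonds go back to a C6=C1 alkene through its epoxide, C4–Br to a C4 ketone, and the bromovinyl group to an ester.
The ring is then cut at C2–C3 and C5–C6 into methacrolein (C2, C1 with its methyl, C6) and ethyl 2-methylacetoacetate (C3 with its methyl and ester, C4, C5).
Enabling feature: C4 lies between C3 and C5, so as a ketone it makes both neighbours nucleophilic, while C1 lies between C2 and C6 as the α-carbon of an enal whose β-carbon and carbonyl carbon are electrophilic; the cyclohexane therefore closes in one Michael/aldol (3+3) event, the only ring-forming step.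
Forward order: annulation, deconjugation to the C6=C1 alkene, C4 reduction, epoxidation, C4–Br, ester to (E)-bromovinyl, C1–Cl, C6–Cl.
Stereochemistry: C3 from the chiral catalyst in step 1; C4 by chelation-controlled reduction then SN2 inversion; C1 and C6 by hydroxyl-directed epoxidation followed by two inversions; alkene geometry from the Takai olefination.

Key step: step 1

Assumption: the cupreidine-derived catalyst is taken to give the (R) quaternary centre of 3; if the sense is the opposite one, its pseudoenantiomer derived from cupreine is used.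

Step 1
Reactants: 1 ethyl 2-methyl-3-oxobutanoate; 2 methacrolein
Product: 5 ethyl (1R)-1,5-dimethyl-2-oxocyclohex-3-ene-1-carboxylate, via Michael adduct 3 (not isolated), via aldol 4 (not isolated)
Conditions: 9-O-benzylcupreidine (10 mol %), 2 (2 equiv), CH2Cl2, −20 °C to rt; then TsOH·H2O (20 mol %), toluene, 80 °C, one pot
Reagents that add atoms: none
Why: The quinuclidine nitrogen of the catalyst deprotonates 1 while its 6′-OH hydrogen-bonds to methacrolein, so the chiral ion pair adds through the α-carbon of 1 to the β-CH2 of the enal (bond C3–C2), and the acid then drives aldol condensation of the methyl ketone carbon (C5) onto the aldehyde (C6). The closest known reaction type is the Robinson-type Michael/aldol annulation of α-substituted β-ketoesters with enals under bifunctional cinchona catalysis. The ring closes in the 6-(enolexo)-exo-trig mode and loss of water gives the C5=C6 enone. The quaternary centre C3 is set by the catalyst, which shields one face of the hydrogen-bonded enolate; the CH(CH3) centre at C1 forms as a mixture that step 2 erases. The step needs C- over O-attack and 1,4- over 1,2-addition, which the soft stabilised enolate should secure, and a single ring size, which is secured because the only other aldol (aldehyde α-carbon onto the ketone) would give a four-membered ring.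

Step 2
Reactants: 5 ethyl (1R)-1,5-dimethyl-2-oxocyclohex-3-ene-1-carboxylate
Product: 7 ethyl (1R)-1,5-dimethyl-2-oxocyclohex-4-ene-1-carboxylate, via potassium dienolate 6 (not isolated)
Conditions: KN(SiMe3)2 (1.2 equiv), THF, −78 °C; then AcOH, −78 °C
Reagents that add atoms: none
Why: Deconjugation by kinetic protonation of an extended enolate: C3 is quaternary, so the base can only remove the γ-hydrogen at C1, and α-protonation of the dienolate at C5 should give the β,γ-enone with the C6=C1 double bond while C3 stays untouched.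

Step 3
Reactants: 7 ethyl (1R)-1,5-dimethyl-2-oxocyclohex-4-ene-1-carboxylate
Product: 8 ethyl (1R,2R)-2-hydroxy-1,5-dimethylcyclohex-4-ene-1-carboxylate
Conditions: Zn(BH4)2, Et2O, −20 to 0 °C; aq. NH4Cl
Reagents that add atoms: none
Why: Chelation-controlled hydride reduction: zinc bridges the ketone and ester carbonyls, which holds the ester equatorial and the C3 methyl axial, so hydride should enter axially anti to that methyl and place the C4 hydroxyl trans to the ester.

Step 4
Reactants: 8 ethyl (1R,2R)-2-hydroxy-1,5-dimethylcyclohex-4-ene-1-carboxylate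
Product: 9 ethyl (1R,3R,4R,6S)-4-hydroxy-1,3-dimethyl-7-oxabicyclo[4.1.0]heptane-3-carboxylate
Conditions: VO(acac)2 (5 mol %), t-BuOOH (1.5 equiv), CH2Cl2, 0 °C to rt
Reagents that add atoms: tert-butyl hydroperoxide CC(C)(C)OO
Why: Hydroxyl-directed epoxidation of a homoallylic alcohol: the vanadate ester of the pseudoaxial C4–OH should deliver oxygen to the C6=C1 double bond on its own face, which sets both epoxide carbons cis to the hydroxyl and trans to the ester.

Step 5
Reactants: 9 ethyl (1R,3R,4R,6S)-4-hydroxy-1,3-dimethyl-7-oxabicyclo[4.1.0]heptane-3-carboxylate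
Product: 11 ethyl (1R,3S,4S,6S)-4-bromo-1,3-dimethyl-7-oxabicyclo[4.1.0]heptane-3-carboxylate, via triflate 10 (not isolated)
Conditions: Tf2O, 2,6-lutidine, CH2Cl2, −40 °C; then n-Bu4NBr, toluene, rt to 40 °C
Reagents that add atoms: tetra-n-butylammonium bromide CCCC[N+](CCCC)(CCCC)CCCC.[Br-]; trifluoromethanesulfonic anhydride O=S(=O)(OS(=O)(=O)C(F)(F)F)C(F)(F)F (its atoms stay in 10 only)
Why: SN2 displacement of a secondary triflate by bromide with inversion at C4: the ester on C3 disfavours ionisation and the leaving group is axial, so backside attack should give the bromide cis to the ester while the acid-free conditions leave the epoxide closed.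

Step 6
Reactants: 11 ethyl (1R,3S,4S,6S)-4-bromo-1,3-dimethyl-7-oxabicyclo[4.1.0]heptane-3-carboxylate
Product: 12 [(1R,3S,4S,6S)-4-bromo-1,3-dimethyl-7-oxabicyclo[4.1.0]heptan-3-yl]methanol
Conditions: i-Bu2AlH (2.5 equiv), CH2Cl2, −78 °C
Reagents that add atoms: none
Why: Ester reduction with i-Bu2AlH to the primary alcohol at low temperature, where a trisubstituted epoxide and a secondary alkyl bromide are normally inert.

Step 7
Reactants: 12 [(1R,3S,4S,6S)-4-bromo-1,3-dimethyl-7-oxabicyclo[4.1.0]heptan-3-yl]methanol
Product: 13 (1R,3S,4S,6S)-4-bromo-1,3-dimethyl-7-oxabicyclo[4.1.0]heptane-3-carbaldehyde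
Conditions: Dess–Martin periodinane, NaHCO3, CH2Cl2, 0 °C to rt
Reagents that add atoms: none
Why: Dess–Martin oxidation of a primary alcohol under buffered conditions; the aldehyde has no α-hydrogen, so it can neither epimerise nor eliminate the β-bromide.

Step 8
Reactants: 13 (1R,3S,4S,6S)-4-bromo-1,3-dimethyl-7-oxabicyclo[4.1.0]heptane-3-carbaldehyde
Product: 14 (1R,3S,4S,6S)-4-bromo-3-[(E)-2-bromoethenyl]-1,3-dimethyl-7-oxabicyclo[4.1.0]heptane
Conditions: CrBr2 (6 equiv), CHBr3 (2 equiv), THF, 0 °C to rt
Reagents that add atoms: bromoform BrC(Br)Br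
Why: Takai olefination: the geminal dichromium species from bromoform adds to the aldehyde and anti elimination should give the (E)-bromoalkene, CrBr2 being used so that no chloride can enter the vinyl halide.

Step 9
Reactants: 14 (1R,3S,4S,6S)-4-bromo-3-[(E)-2-bromoethenyl]-1,3-dimethyl-7-oxabicyclo[4.1.0]heptane
Product: 15 (1S,2S,4S,5S)-5-bromo-4-[(E)-2-bromoethenyl]-2-chloro-2,4-dimethylcyclohexan-1-ol
Conditions: HCl (2 M in Et2O, 1.5 equiv), CH2Cl2, −40 °C
Reagents that add atoms: hydrogen chloride Cl
Why: Acid-promoted epoxide opening: chloride should attack the protonated epoxide at the tertiary carbon C1 with inversion (Markovnikov, trans-diaxial by the Fürst–Plattner rule), giving the tertiary chloride on the face opposite to the former epoxide oxygen and the axial C6 alcohol.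

Step 10
Reactants: 15 (1S,2S,4S,5S)-5-bromo-4-[(E)-2-bromoethenyl]-2-chloro-2,4-dimethylcyclohexan-1-ol
Product: 16 (1S,2S,4S,5R)-1-bromo-2-[(E)-2-bromoethenyl]-4,5-dichloro-2,4-dimethylcyclohexane
Conditions: PPh3, N-chlorosuccinimide, CH2Cl2 then toluene, 0 to 60 °C
Reagents that add atoms: N-chlorosuccinimide O=C1CCC(=O)N1Cl
Why: Appel-type deoxychlorination: the alkoxyphosphonium ion at C6 should be displaced by chloride in an SN2 step with inversion, which places the second chlorine cis to the first and completes the target.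

**Compound list**
1 | ethyl 2-methyl-3-oxobutanoate (racemic) | CCOC(=O)C(C)C(C)=O | starting material
2 | methacrolein (2-methylprop-2-enal) | CC(=C)C=O | starting material
3 | ethyl (2R)-2-acetyl-2,4-dimethyl-5-oxopentanoate (both C4 epimers) | CCOC(=O)[C@](C)(CC(C)C=O)C(C)=O | intermediate
4 | ethyl (1R)-4-hydroxy-1,5-dimethyl-2-oxocyclohexane-1-carboxylate (epimers at C4 and C5) | CCOC(=O)[C@]1(C)CC(C)C(O)CC1=O | intermediate
5 | ethyl (1R)-1,5-dimethyl-2-oxocyclohex-3-ene-1-carboxylate (both C5 epimers) | CCOC(=O)[C@]1(C)CC(C)C=CC1=O | intermediate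
6 | potassium (6R)-6-(ethoxycarbonyl)-4,6-dimethylcyclohexa-1,3-dien-1-olate | CCOC(=O)[C@]1(C)CC(C)=CC=C1[O-].[K+] | intermediate
7 | ethyl (1R)-1,5-dimethyl-2-oxocyclohex-4-ene-1-carboxylate | CCOC(=O)[C@]1(C)CC(C)=CCC1=O | intermediate
8 | ethyl (1R,2R)-2-hydroxy-1,5-dimethylcyclohex-4-ene-1-carboxylate (hydroxyl trans to the ester) | CC1=CC[C@@H](O)[C@](C)(C(=O)OCC)C1 | intermediate
9 | ethyl (1R,3R,4R,6S)-4-hydroxy-1,3-dimethyl-7-oxabicyclo[4.1.0]heptane-3-carboxylate (epoxide cis to the hydroxyl) | C[C@]12O[C@H]1C[C@@H](O)[C@](C)(C(=O)OCC)C2 | intermediate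
10 | ethyl (1R,3R,4R,6S)-1,3-dimethyl-4-{[(trifluoromethyl)sulfonyl]oxy}-7-oxabicyclo[4.1.0]heptane-3-carboxylate | C[C@]12O[C@H]1C[C@@H](OS(=O)(=O)C(F)(F)F)[C@](C)(C(=O)OCC)C2 | intermediate
11 | ethyl (1R,3S,4S,6S)-4-bromo-1,3-dimethyl-7-oxabicyclo[4.1.0]heptane-3-carboxylate (bromine cis to the ester) | C[C@]12O[C@H]1C[C@H](Br)[C@](C)(C(=O)OCC)C2 | intermediate
12 | [(1R,3S,4S,6S)-4-bromo-1,3-dimethyl-7-oxabicyclo[4.1.0]heptan-3-yl]methanol | C[C@]12O[C@H]1C[C@H](Br)[C@](C)(CO)C2 | intermediate
13 | (1R,3S,4S,6S)-4-bromo-1,3-dimethyl-7-oxabicyclo[4.1.0]heptane-3-carbaldehyde | C[C@]12O[C@H]1C[C@H](Br)[C@](C)(C=O)C2 | intermediate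
14 | (1R,3S,4S,6S)-4-bromo-3-[(E)-2-bromoethenyl]-1,3-dimethyl-7-oxabicyclo[4.1.0]heptane | C[C@]12O[C@H]1C[C@H](Br)[C@](C)(/C=C/Br)C2 | intermediate
15 | (1S,2S,4S,5S)-5-bromo-4-[(E)-2-bromoethenyl]-2-chloro-2,4-dimethylcyclohexan-1-ol | C[C@]1(Cl)C[C@@](C)(/C=C/Br)[C@@H](Br)C[C@@H]1O | intermediate
16 | (1S,2S,4S,5R)-1-bromo-2-[(E)-2-bromoethenyl]-4,5-dichloro-2,4-dimethylcyclohexane | C[C@]1(Cl)C[C@@](C)(/C=C/Br)[C@@H](Br)C[C@H]1Cl | target

**Total step count:** 10. **Longest linear sequence:** 10 steps (from 1 and 2).

**Steps most likely to fail**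

Step 1. The α-branched enal may add sluggishly and the catalyst may discriminate the enolate faces incompletely, so the quaternary centre could form slowly or with low enantiomeric purity. Fallback (sets out from 1 and 2, comes back at 8): 1 and 2 are joined with an achiral base (DABCO, CH2Cl2) and then TsOH as in step 1, which should give, by way of the racemic Michael adduct F1 and the racemic aldol F2, the racemic enone F3. Deconjugation as in step 2, by way of the racemic potassium dienolate F4, should give the racemic β,γ-enone F5. A ketoreductase chosen by screening (NADPH recycled with isopropanol, buffer, 30 °C) should then reduce only the (R)-ketone, from the face that gives 8. Asymmetric catalysis is thus replaced by an enzymatic kinetic resolution, and 8 rejoins the route.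

Step 5. Substitution at the carbon next to the quaternary centre may be slow, so that elimination towards C5 or opening of the epoxide by bromide competes. Fallback (sets out from 7, comes back at 11): 7 is reduced without chelation (NaBH4, MeOH, −40 °C; ester axial, axial hydride attack anti to it) to the epimeric alcohol F6, with the hydroxyl cis to the ester. Its quinoline-8-sulfonate F7 (quinoline-8-sulfonyl chloride, pyridine, DMAP) is treated with TiBr4 (CH2Cl2, −78 °C), which should deliver bromide from the front side of the titanium-chelated leaving group with retention and give the bromo alkene F8. Epoxidation with m-CPBA (CH2Cl2, 0 °C), anti to the ester and the bromine that share the upper face, should then give 11. The inverting SN2 step is thus replaced by a retentive front-side substitution, and the epoxide is introduced only afterwards under steric control.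

Step 10. The axial chlorine at C1 lies antiperiplanar to the activated C6 oxygen and may take part as a neighbouring group, so that retention, a chlorine shift or elimination replaces the clean inversion. Fallback (sets out from 15, comes back at 16): 15 is oxidised (Dess–Martin periodinane, CH2Cl2) to the α-chloro ketone F9. NaBH4 (MeOH, −78 °C) should attack anti to the axial C–Cl bond and give the cis-chlorohydrin F10, whose equatorial hydroxyl is no longer antiperiplanar to the chlorine. SOCl2 in dioxane should form the chlorosulfite F11, which collapses by internal return (SNi) with retention to 16.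

**Further compounds**
F1 | step 1 | racemic ethyl 2-acetyl-2,4-dimethyl-5-oxopentanoate | CCOC(=O)C(C)(CC(C)C=O)C(C)=O
F2 | step 1 | racemic ethyl 4-hydroxy-1,5-dimethyl-2-oxocyclohexane-1-carboxylate | CCOC(=O)C1(C)CC(C)C(O)CC1=O
F3 | step 1 | racemic ethyl 1,5-dimethyl-2-oxocyclohex-3-ene-1-carboxylate | CCOC(=O)C1(C)CC(C)C=CC1=O
F4 | step 1 | racemic potassium 6-(ethoxycarbonyl)-4,6-dimethylcyclohexa-1,3-dien-1-olate | CCOC(=O)C1(C)CC(C)=CC=C1[O-].[K+]
F5 | step 1 | racemic ethyl 1,5-dimethyl-2-oxocyclohex-4-ene-1-carboxylate | CCOC(=O)C1(C)CC(C)=CCC1=O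
F6 | step 5 | ethyl (1R,2S)-2-hydroxy-1,5-dimethylcyclohex-4-ene-1-carboxylate | CC1=CC[C@H](O)[C@](C)(C(=O)OCC)C1
F7 | step 5 | ethyl (1R,2S)-1,5-dimethyl-2-(quinolin-8-ylsulfonyloxy)cyclohex-4-ene-1-carboxylate | CC1=CC[C@H](OS(=O)(=O)c2cccc3cccnc23)[C@](C)(C(=O)OCC)C1
F8 | step 5 | ethyl (1S,2S)-2-bromo-1,5-dimethylcyclohex-4-ene-1-carboxylate | CC1=CC[C@H](Br)[C@](C)(C(=O)OCC)C1
F9 | step 10 | (2S,4S,5S)-5-bromo-4-[(E)-2-bromoethenyl]-2-chloro-2,4-dimethylcyclohexan-1-one | C[C@]1(Cl)C[C@@](C)(/C=C/Br)[C@@H](Br)CC1=O
F10 | step 10 | (1R,2S,4S,5S)-5-bromo-4-[(E)-2-bromoethenyl]-2-chloro-2,4-dimethylcyclohexan-1-ol | C[C@]1(Cl)C[C@@](C)(/C=C/Br)[C@@H](Br)C[C@H]1O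
F11 | step 10 | chlorosulfite of F10 | C[C@]1(Cl)C[C@@](C)(/C=C/Br)[C@@H](Br)C[C@H]1OS(Cl)=O
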